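## Analysis of the target

Compound 13 is an isoflavone: a 4H-chromen-4-one in which the pyranone ring C is fused to the benzo ring A and carries a 3,4,5-trimethoxyphenyl group (ring B) at C3. Ring A bears a free hydroxyl at C6 and a methoxyl at C7, and C2, C5 and C8 carry hydrogen. The molecule is flat and achiral, so there is no stereocentre and no configuration to set. The sensitive sites are the C6 phenol (para to O1 and ortho to the C7 methoxyl, so easily oxidised in base and air), the pyranone ring (opened by hydroxide at C2) and the four aryl methyl ethers, which must survive whatever unmasks O6. The difficulties are constitutional: O6 and O7 are neighbours and must be distinguished, ring C must be fused so that C4a lies para to the C7 methoxyl, and C2 must end at the CH level next to a C4 ketone. The strategy rests on the two bonds that tie ring A to the three-carbon unit C2–C3–C4, namely C4–C4a and O1–C2. A phenol and an arylmalonate form exactly these two bonds, with the ring B aryl already on C3. The price is that C2 arrives as a lactone carbonyl and has to be taken down one oxidation level afterwards.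

## Retrosynthetic reasoning

**13 to 12.** The last operation only unmasks O6; no skeletal bond is cut. A benzyl ether is chosen because it is already present in 1, so O6 and O7 are distinguished from the first step. It also comes off by hydrogenolysis without touching the four methyl ethers.

**12 to 9.** The chromone is read as the hydrolysis product of the 4-methoxychromenylium ion 11, which is 12 methylated on its carbonyl oxygen. Ion 11 comes from lactol 10 by loss of hydroxide from C2, and 10 comes from lactone 9 by addition of one hydride to C2. This interchange moves C2 from the formyl to the carboxyl oxidation level and turns the C4 ketone into an enol ether. The gain is that ring C then has the oxidation pattern of a 4-hydroxycoumarin, which a malonate can build. The forward reaction must stop the hydride at the lactol stage and then expel the C4 methyl group as the alcohol.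

**9 to 8.** The O-methyl group at C4 is removed. In the forward direction the methylation fixes the enol of 8 so that C2 is the only carbonyl offered to the hydride, and it prepares the C4 oxygen to leave later.

**8 to 3 and 6.** The bonds O1–C2 and C4–C4a are cut together. Both join ring A to the two carbonyl carbons of a malonate, so the symmetric diester 6 can deliver C2, C3 and C4 with the ring B aryl in place and without any regiochemical question on the three-carbon side. Phenol 3 supplies O1 and the nucleophilic ring carbon. Cutting the C3–aryl bond instead would demand a halogenated heterocycle and a cross-coupling. The forward reaction acylates the oxygen first (mixed ester 7) and then the ring carbon para to the methoxyl, not the carbon between the two oxygens.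

**3 to 1.** The phenolic C–O bond is traced back to a formyl C–C bond, since aryl migration in a peracid adduct turns the aldehyde into a formate (2) and then the phenol. Aldehyde 1 already has the methoxyl and the benzyloxy group in the 3,4-relationship the target needs.

**6 to 4 and 5.** The aryl–C3 bond is cut to aryl bromide 4 and malonate 5. A palladium-catalysed enolate arylation makes it in one step and leaves both ester groups for the annulation.

## Alternatives that were turned down

**Alternative 1:** Here C4–C4a and C8a–O1 are cut together, so that ring A arrives as an aryne and the rest as 2-(3,4,5-trimethoxyphenyl)acetic acid A2.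
- **Forward key step:** fluoride frees the aryne from 4,5-bis(benzyloxy)-2-(trimethylsilyl)phenyl trifluoromethanesulfonate A1. The carboxylate oxygen of A2 adds, the aryl anion attacks the acyl carbon, and the four-membered intermediate opens to 1-[4,5-bis(benzyloxy)-2-hydroxyphenyl]-2-(3,4,5-trimethoxyphenyl)ethan-1-one A3. No ring closes; ring C is closed afterwards with a one-carbon electrophile.
- **For:** it is mild and convergent, and C2 enters at its final oxidation level. On both points it is stronger than the malonate route, which needs 250 °C and a redox correction.
- **Against:** two remote alkoxy groups do not direct an aryne, so only a symmetric aryne gives one product. A3 therefore carries the same group on O6 and O7, and the distinction has to be re-made at the end by selective mono-methylation of a 6,7-diol. A1 needs several steps of its own, and plain O-arylation of A2 competes with insertion.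
- **Comparison:** about eight steps against six. The chosen route offers in its place an O6/O7 distinction inherited from 1 and precursors made in one step each.

**Alternative 2:** Ring A is built last, by cutting C4a–C5 and C8–C8a.
- **Forward key step:** 2,3-bis(trimethylsilyloxy)buta-1,3-diene A5 is added across the unsubstituted C5=C6 bond of 3-(3,4,5-trimethoxyphenyl)-4H-pyran-4-one A4 under silyl triflate activation. This closes the carbocycle as racemic cis-3-(3,4,5-trimethoxyphenyl)-6,7-bis(trimethylsilyloxy)-4a,5,8,8a-tetrahydro-4H-chromen-4-one A6.
- **For:** ring A oxygenation comes from the diene, and no electrophilic substitution regiochemistry arises.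
- **Against:** the C5=C6 bond of A4 is part of a vinylogous ester and a poor dienophile. After O-silylation the pyrylium ion is more likely to take the diene at C6 or C2 in a single Michael-type bond formation than to complete the annulation. A6 then needs two dehydrogenations to become aromatic, under conditions that threaten the resulting catechol, followed by a selective O7 methylation. Two stereocentres are made only to be destroyed, and A4 itself takes several steps.
- **Comparison:** it is longer and rests on an untested annulation, and it has no point on which it beats the chosen route for this flat target. The chosen key step is a known reaction type.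

**Alternative 3:** Ring A is again made de novo, by cutting C5–C6 and C4a–C8a.
- **Forward key step:** methyl tetronate A7 is silylated to 4-methoxy-2-(trimethylsilyloxy)furan A8, which adds across the alkynyl ketone 1-(3,4,5-trimethoxyphenyl)but-3-yn-2-one A9. The oxanorbornadiene opens at the silyloxy-bearing bridgehead and aromatises to 1-(2,5-dihydroxy-4-methoxyphenyl)-2-(3,4,5-trimethoxyphenyl)ethan-1-one A10.
- **For:** the polarised diene and ynone fix the regiochemistry. A10 has O6 free and O7 methylated with no protecting group, and one further one-carbon closure would give 13 at the correct oxidation level. In step count and protecting-group economy it is at least as good as the chosen route, and it needs no redox correction.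
- **Against:** A9 is a terminal ynone with an acidic benzylic methylene and is prone to isomerisation and polymerisation. A8 is labile and may stop at conjugate addition. The hydroquinone A10 oxidises easily to the quinone.
- **Comparison:** the chosen route offers in its place stable intermediates throughout, cheap aromatic starting materials, and an acidic key product that can be purified by base extraction.

Key step: step 3

Remark on the chemistry: 13 has no stereocentre. The only stereocentre on the route, C2 of lactol 10, forms racemic and is erased in the same flask.

## Route

Step 1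
Reactants: 1 4-(benzyloxy)-3-methoxybenzaldehyde
Product: 3 4-(benzyloxy)-3-methoxyphenol, via 4-(benzyloxy)-3-methoxyphenyl formate 2 (not isolated)
Conditions: mCPBA, CH2Cl2, 0 °C to rt; aq. Na2SO3/NaHCO3 wash; then K2CO3 (cat.), MeOH, rt
Reagents that add atoms: 3-chloroperoxybenzoic acid (mCPBA), OOC(=O)c1cccc(Cl)c1
Why: Baeyer–Villiger (Dakin-type) oxidation: in the peracid adduct of the electron-rich aldehyde 1 the aryl group migrates in preference to hydrogen and gives formate 2; base-catalysed methanolysis of this activated aryl formate should free phenol 3, and the benzyl and methyl ethers are inert to both stages.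

Step 2
Reactants: 4 5-bromo-1,2,3-trimethoxybenzene; 5 diethyl propanedioate (diethyl malonate)
Product: 6 diethyl 2-(3,4,5-trimethoxyphenyl)propanedioate
Conditions: Pd(dba)2 (2 mol%), P(t-Bu)3 (4 mol%), K3PO4 (3 equiv), toluene, 70 °C
Reagents that add atoms: none
Why: Palladium-catalysed α-arylation of a malonate enolate (Buchwald–Hartwig-type C–C coupling): the unhindered bromide 4 adds oxidatively to zerovalent palladium bearing the bulky electron-rich phosphine, the potassium enolate of 5 exchanges for bromide and reductive elimination forms the aryl–C bond; the product is more acidic than 5 and rests as its enolate, which should prevent a second arylation.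

Step 3
Reactants: 3 4-(benzyloxy)-3-methoxyphenol; 6 diethyl 2-(3,4,5-trimethoxyphenyl)propanedioate
Product: 8 6-(benzyloxy)-4-hydroxy-7-methoxy-3-(3,4,5-trimethoxyphenyl)-2H-chromen-2-one, via mixed aryl ethyl malonate 7 (not isolated)
Conditions: Ph2O, Ar, 190 °C then 250 °C, EtOH distilled off
Reagents that add atoms: none
Why: This is the thermal cyclocondensation of a phenol with a 2-aryl malonic ester, the known malonate route to 3-aryl-4-hydroxycoumarins. On heating, 6 loses ethanol to an aryl(ethoxycarbonyl)ketene that acylates the phenol oxygen of 3 (bond O1–C2) and gives mixed ester 7; a second loss of ethanol from 7 gives an (aryloxycarbonyl)ketene. Its sp carbon is attacked by the ring carbon ortho to the ester oxygen (bond C4–C4a) in an intramolecular Friedel–Crafts acylation, a six-membered closure of ring C that is 6-exo-dig with respect to the ketene C=O, and tautomerisation gives the 4-hydroxycoumarin. No stereocentre is formed. The step needs closure at the carbon para to the methoxyl (future C4a) and not at the carbon between the two oxygens (future C8); the para-methoxyl activates the first site, and the second is flanked on both sides and crowded. Distilling out ethanol drives both equilibria, and holding at 190 °C until 3 is O-acylated before going to 250 °C keeps the free electron-rich phenol away from the highest temperature, which should spare the benzyl ether. Product 8 is acidic and should separate from neutral by-products by extraction into aqueous Na2CO3 and re-acidification.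

Step 4
Reactants: 8 6-(benzyloxy)-4-hydroxy-7-methoxy-3-(3,4,5-trimethoxyphenyl)-2H-chromen-2-one
Product: 9 6-(benzyloxy)-4,7-dimethoxy-3-(3,4,5-trimethoxyphenyl)-2H-chromen-2-one
Conditions: Me2SO4 (1.2 equiv), K2CO3, acetone, reflux
Reagents that add atoms: dimethyl sulfate, COS(=O)(=O)OC
Why: Williamson-type O-alkylation of the ambident 4-hydroxycoumarin anion with a hard electrophile; C3 is fully substituted and shielded by the aryl group, and under these conditions alkylation at the C4 oxygen (retaining the lactone carbonyl) should dominate over alkylation at the C2 oxygen.

Step 5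
Reactants: 9 6-(benzyloxy)-4,7-dimethoxy-3-(3,4,5-trimethoxyphenyl)-2H-chromen-2-one
Product: 12 6-(benzyloxy)-7-methoxy-3-(3,4,5-trimethoxyphenyl)-4H-chromen-4-one, via lactol 10 (not isolated), via 4-methoxychromenylium chloride 11 (not isolated)
Conditions: i-Bu2AlH (1.1 equiv), CH2Cl2, −78 °C; then 2 M HCl, THF, 0 °C to rt
Reagents that add atoms: water, O
Why: Proposed new method: one hydride should add to the lactone carbonyl C2 of the vinylogous carbonate 9 to give an aluminium acetal that holds at −78 °C and is protonated to the racemic lactol 10; acid then ionises the C2–OH bond to the 4-methoxychromenylium ion 11 (stabilised by O1, the C4 methoxyl and the ring A oxygens), water adds at C4 and methanol leaves, which gives chromone 12 and erases the C2 stereocentre, while any ring-opened hydroxy-enal tautomer of 10 should converge on 12 through enol ether hydrolysis and dehydration of the 2-hydroxyisoflavanone; the closest known reaction types are the i-Bu2AlH reduction of coumarins to 2H-chromen-2-ols and the hydrolysis of 4-alkoxybenzopyrylium salts to chromones.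

Step 6
Reactants: 12 6-(benzyloxy)-7-methoxy-3-(3,4,5-trimethoxyphenyl)-4H-chromen-4-one
Product: 13 6-hydroxy-7-methoxy-3-(3,4,5-trimethoxyphenyl)-4H-chromen-4-one
Conditions: H2 (1 atm), 10% Pd/C, EtOAc–MeOH, rt
Reagents that add atoms: none
Why: Hydrogenolysis of the benzylic C–O bond on palladium; the aryl methyl ethers are inert, and the trisubstituted C2=C3 bond of the vinylogous ester should be reduced far more slowly than the benzyl ether is cleaved at atmospheric pressure.

## Compound list

1 | 4-(benzyloxy)-3-methoxybenzaldehyde | COc1cc(C=O)ccc1OCc1ccccc1 | starting material
2 | 4-(benzyloxy)-3-methoxyphenyl formate | COc1cc(OC=O)ccc1OCc1ccccc1 | intermediate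
3 | 4-(benzyloxy)-3-methoxyphenol | COc1cc(O)ccc1OCc1ccccc1 | intermediate
4 | 5-bromo-1,2,3-trimethoxybenzene | COc1cc(Br)cc(OC)c1OC | starting material
5 | diethyl propanedioate (diethyl malonate) | CCOC(=O)CC(=O)OCC | starting material
6 | diethyl 2-(3,4,5-trimethoxyphenyl)propanedioate | CCOC(=O)C(C(=O)OCC)c1cc(OC)c(OC)c(OC)c1 | intermediate
7 | 1-[4-(benzyloxy)-3-methoxyphenyl] 3-ethyl 2-(3,4,5-trimethoxyphenyl)propanedioate (racemic) | CCOC(=O)C(C(=O)Oc1ccc(OCc2ccccc2)c(OC)c1)c1cc(OC)c(OC)c(OC)c1 | intermediate
8 | 6-(benzyloxy)-4-hydroxy-7-methoxy-3-(3,4,5-trimethoxyphenyl)-2H-chromen-2-one | COc1cc2oc(=O)c(-c3cc(OC)c(OC)c(OC)c3)c(O)c2cc1OCc1ccccc1 | intermediate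
9 | 6-(benzyloxy)-4,7-dimethoxy-3-(3,4,5-trimethoxyphenyl)-2H-chromen-2-one | COc1cc2oc(=O)c(-c3cc(OC)c(OC)c(OC)c3)c(OC)c2cc1OCc1ccccc1 | intermediate
10 | 6-(benzyloxy)-4,7-dimethoxy-3-(3,4,5-trimethoxyphenyl)-2H-chromen-2-ol (racemic at C2) | COc1cc2OC(O)C(c3cc(OC)c(OC)c(OC)c3)=C(OC)c2cc1OCc1ccccc1 | intermediate
11 | 6-(benzyloxy)-4,7-dimethoxy-3-(3,4,5-trimethoxyphenyl)chromenylium chloride | COc1cc2[o+]cc(-c3cc(OC)c(OC)c(OC)c3)c(OC)c2cc1OCc1ccccc1.[Cl-] | intermediate
12 | 6-(benzyloxy)-7-methoxy-3-(3,4,5-trimethoxyphenyl)-4H-chromen-4-one | COc1cc2occ(-c3cc(OC)c(OC)c(OC)c3)c(=O)c2cc1OCc1ccccc1 | intermediate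
13 | 6-hydroxy-7-methoxy-3-(3,4,5-trimethoxyphenyl)-4H-chromen-4-one | COc1cc2occ(-c3cc(OC)c(OC)c(OC)c3)c(=O)c2cc1O | target

## Step count and least certain steps

Total step count: 6. Longest linear sequence: 5 steps (1 to 3 to 8 to 9 to 12 to 13; the branch from 4 through 6 is equally long).

**Step 5 (reduction and ionisation).**
- **What may go wrong:** over-reduction or misdirected hydride delivery. The aluminium acetal at C2 may collapse already at −78 °C, because an aryloxide is a good leaving group. The β-methoxy enal so released can then take a second hydride and end as the allylic alcohol. Conversely, the electron-rich vinylogous carbonate carbonyl may react sluggishly, and hydride attack at C4 with loss of methoxide is conceivable.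
- **Fallback (from 8, back at 12):** C2 is excised and put back at the right oxidation level by known chemistry. Boiling aqueous NaOH under N2 opens the lactone of 8, and the β-keto acid decarboxylates (the classical ketonic cleavage of 4-hydroxycoumarins) to 1-[5-(benzyloxy)-2-hydroxy-4-methoxyphenyl]-2-(3,4,5-trimethoxyphenyl)ethan-1-one F1. Heating F1 with N,N-dimethylformamide dimethyl acetal in toluene should give 1-[5-(benzyloxy)-2-hydroxy-4-methoxyphenyl]-3-(dimethylamino)-2-(3,4,5-trimethoxyphenyl)prop-2-en-1-one F2 (alkene geometry immaterial). F2 cyclises with loss of dimethylamine to 12. Step 4 then becomes unnecessary.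

**Step 3 (key step).**
- **What may go wrong:** thermal or acid-promoted loss or migration of the benzyl group at 250 °C, since the ether is electron-rich and the product is an acid. The reaction may also stall at the O-acylated stage 7, 6 may lose an ester group, or a minor amount may close at the crowded carbon between the two oxygens.
- **Fallback (from 3, back at 12):** the order of bond formation is reversed and the malonate is abandoned. A Hoesch reaction of 3 with (3,4,5-trimethoxyphenyl)acetonitrile (ZnCl2, dry HCl, Et2O, 0 °C) acylates the same ring carbon para to the methoxyl and gives 1-[5-(benzyloxy)-2-hydroxy-4-methoxyphenyl]-2-(3,4,5-trimethoxyphenyl)ethan-1-iminium chloride F3. Warm water hydrolyses F3 to the deoxybenzoin F1 described above, which is closed to 12 with N,N-dimethylformamide dimethyl acetal as in the preceding fallback. This bypasses steps 4 and 5.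

**Step 4 (O-methylation).**
- **What may go wrong:** alkylation of the ambident anion at the C2 oxygen, which gives the isomeric 2-methoxychromen-4-one, or slow reaction at the hindered C4 oxygen.
- **Fallback (from 8, back at 9):** the C4 oxygen is replaced, not alkylated. POCl3 with Et3N in MeCN at 80 °C should convert 8 into 6-(benzyloxy)-4-chloro-7-methoxy-3-(3,4,5-trimethoxyphenyl)-2H-chromen-2-one F4. NaOMe in MeOH then displaces chloride at C4 by addition–elimination and gives 9 with unambiguous regiochemistry.

**Step 6 (debenzylation).**
- **What may go wrong:** partial saturation of the C2=C3 bond to the isoflavanone, or slow hydrogenolysis if 12 is poorly soluble.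
- **Fallback (from 12, directly to 13):** Lewis-acid debenzylation with BCl3 and pentamethylbenzene as cation scavenger in CH2Cl2 at −78 °C. At that temperature the benzyl ether should cleave faster than the methyl ethers, none of which is chelated to the C4 carbonyl.

## Further compounds

F1 | step 5 | 1-[5-(benzyloxy)-2-hydroxy-4-methoxyphenyl]-2-(3,4,5-trimethoxyphenyl)ethan-1-one | COc1cc(O)c(cc1OCc1ccccc1)C(=O)Cc1cc(OC)c(OC)c(OC)c1
F2 | step 5 | 1-[5-(benzyloxy)-2-hydroxy-4-methoxyphenyl]-3-(dimethylamino)-2-(3,4,5-trimethoxyphenyl)prop-2-en-1-one (alkene geometry not defined) | COc1cc(O)c(cc1OCc1ccccc1)C(=O)C(=CN(C)C)c1cc(OC)c(OC)c(OC)c1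
F3 | step 3 | 1-[5-(benzyloxy)-2-hydroxy-4-methoxyphenyl]-2-(3,4,5-trimethoxyphenyl)ethan-1-iminium chloride | COc1cc(O)c(cc1OCc1ccccc1)C(=[NH2+])Cc1cc(OC)c(OC)c(OC)c1.[Cl-]
F4 | step 4 | 6-(benzyloxy)-4-chloro-7-methoxy-3-(3,4,5-trimethoxyphenyl)-2H-chromen-2-one | COc1cc2oc(=O)c(-c3cc(OC)c(OC)c(OC)c3)c(Cl)c2cc1OCc1ccccc1
F0 | step 6 | none | none
A1 | alternative 1 | 4,5-bis(benzyloxy)-2-(trimethylsilyl)phenyl trifluoromethanesulfonate | C[Si](C)(C)c1cc(OCc2ccccc2)c(OCc2ccccc2)cc1OS(=O)(=O)C(F)(F)F
A2 | alternative 1 | 2-(3,4,5-trimethoxyphenyl)acetic acid | COc1cc(CC(=O)O)cc(OC)c1OC
A3 | alternative 1 | 1-[4,5-bis(benzyloxy)-2-hydroxyphenyl]-2-(3,4,5-trimethoxyphenyl)ethan-1-one | COc1cc(CC(=O)c2cc(OCc3ccccc3)c(OCc3ccccc3)cc2O)cc(OC)c1OC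
A4 | alternative 2 | 3-(3,4,5-trimethoxyphenyl)-4H-pyran-4-one | O=c1ccocc1-c1cc(OC)c(OC)c(OC)c1
A5 | alternative 2 | 2,3-bis(trimethylsilyloxy)buta-1,3-diene | C=C(O[Si](C)(C)C)C(=C)O[Si](C)(C)C
A6 | alternative 2 | racemic cis-3-(3,4,5-trimethoxyphenyl)-6,7-bis(trimethylsilyloxy)-4a,5,8,8a-tetrahydro-4H-chromen-4-one (one enantiomer drawn) | O=C1C(=CO[C@@H]2CC(O[Si](C)(C)C)=C(O[Si](C)(C)C)C[C@H]12)c1cc(OC)c(OC)c(OC)c1
A7 | alternative 3 | 4-methoxyfuran-2(5H)-one (methyl tetronate) | COC1=CC(=O)OC1
A8 | alternative 3 | 4-methoxy-2-(trimethylsilyloxy)furan | COc1coc(O[Si](C)(C)C)c1
A9 | alternative 3 | 1-(3,4,5-trimethoxyphenyl)but-3-yn-2-one | C#CC(=O)Cc1cc(OC)c(OC)c(OC)c1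
A10 | alternative 3 | 1-(2,5-dihydroxy-4-methoxyphenyl)-2-(3,4,5-trimethoxyphenyl)ethan-1-one | COc1cc(O)c(cc1O)C(=O)Cc1cc(OC)c(OC)c(OC)c1
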